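**Retrosynthetic overview**

- Numbering: ring A is C1(Me)–C2(OAc)–C3–C4(OH)(iPr)–C5, ring B is C5–C6(O-angeloyl)–C7–C8(Me)=C9–C10(OBz)–C1; β is the face of the C1 methyl; the target is (1R,2S,4R,5S,6S,10S), trans-fused.
- Feature used: ring B is a latent cyclohepta-1,4-diene. C8=C9 is present, a C6 ketone supplies C5=C6 as its enol, C7 is the methylene between them, and the quaternary C1 is bonded to C10, so the C1–C10 bond can arise from a [3,3] shift of a cis-divinylcyclopropane.
- Late disconnections: the three esters (C6 angelate last); C6–OH and C2–OH from ketones by reduction directed by the C4 hydroxyl; C10–OH by γ-oxidation of a C8 enoate and hydride reduction; the C8 methyl from the enoate carbon.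
- Key disconnection: C7–C8 and C1–C10, by adding the carbene carbon of methyl 2-diazobut-3-enoate to the C6=C7 enol ether of a 2-silyloxydiene, then Cope rearrangement.
- Ring order: ring A first, by ozonolysis and aldol ring contraction of (S)-terpinen-4-ol (C4 from the chiral pool); ring B second, in the key step.

Key step: step 11

Remark on the chemistry: C4 is carried as a triethylsilyl ether (it must last nine steps), and Rh2(S-DOSP)4 is assumed to show the same sense of induction as in its cyclopropanation/Cope reactions with (E)-1-substituted butadienes.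

**Route**

Step 1
Reactants: 1 (S)-terpinen-4-ol
Product: 2 (S)-terpinen-4-ol triethylsilyl ether
Conditions: Et3SiOTf, 2,6-lutidine, CH2Cl2, −78 → 0 °C
Reagents that add atoms: triethylsilyl triflate, CC[Si](CC)(CC)OS(=O)(=O)C(F)(F)F
Why: Silylation of a hindered tertiary alcohol with a silyl triflate and a hindered base; C4 is untouched, and the ether later keeps the hydroxyl from retro-aldol cleavage and from O–H insertion of the carbenoid.

Step 2
Reactants: 2 (S)-terpinen-4-ol triethylsilyl ether
Product: 4 (S)-6-oxo-3-(propan-2-yl)-3-(triethylsilyloxy)heptanal, via secondary ozonide 3 (not isolated)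
Conditions: O3, CH2Cl2, −78 °C; then PPh3, −78 °C → rt
Reagents that add atoms: ozone, [O-][O+]=O
Why: Ozonolysis of the only alkene with reductive work-up gives the 1,6-keto aldehyde; no bond to C4 is broken.

Step 3
Reactants: 4 (S)-6-oxo-3-(propan-2-yl)-3-(triethylsilyloxy)heptanal
Product: 5 (R)-2-methyl-5-(propan-2-yl)-5-(triethylsilyloxy)cyclopent-1-ene-1-carbaldehyde
Conditions: piperidine (cat.), AcOH (cat.), toluene, 4 Å molecular sieves, 80 °C
Reagents that add atoms: none
Why: Amine-catalysed intramolecular aldol condensation: the aldehyde forms its enamine much faster than the ketone, so the aldehyde α-carbon (future C5) attacks the methyl ketone (future C1) in a 5-exo closure and dehydration gives the tetrasubstituted enal (ring A).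

Step 4
Reactants: 5 (R)-2-methyl-5-(propan-2-yl)-5-(triethylsilyloxy)cyclopent-1-ene-1-carbaldehyde
Product: 7 1-[(R)-2-methyl-5-(propan-2-yl)-5-(triethylsilyloxy)cyclopent-1-en-1-yl]ethyl acetate (both carbinol epimers), via bromomagnesium alkoxide 6 (not isolated)
Conditions: MeMgBr, THF, −78 → 0 °C; then Ac2O, 0 °C → rt
Reagents that add atoms: methylmagnesium bromide, C[Mg]Br; acetic anhydride, CC(=O)OC(C)=O
Why: Grignard 1,2-addition to the β,β-disubstituted enal brings in C7, and the alkoxide is acetylated in the same flask; the carbinol centre is a mixture of no consequence because it becomes the C6 ketone in step 8.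

Step 5
Reactants: 7 allylic acetate
Product: 8 1-[(R)-2-methyl-3-oxo-5-(propan-2-yl)-5-(triethylsilyloxy)cyclopent-1-en-1-yl]ethyl acetate
Conditions: Rh2(cap)4 (dirhodium tetrakis(caprolactamate), 1 mol %), t-BuOOH, K2CO3 (0.5 equiv), CH2Cl2, rt
Reagents that add atoms: tert-butyl hydroperoxide, CC(C)(C)OO
Why: Allylic C–H oxidation by tert-butylperoxyl radicals at C2, the only ring methylene next to the tetrasubstituted alkene (C4 is quaternary; the methyl and the acetoxy-bearing C–H are less reactive), gives the cyclopentenone.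

Step 6
Reactants: 8 cyclopentenone acetate
Product: 9 1-[(8R)-6-methyl-8-(propan-2-yl)-8-(triethylsilyloxy)-1,4-dioxaspiro[4.4]non-6-en-7-yl]ethyl acetate
Conditions: Me3SiOCH2CH2OSiMe3, Me3SiOTf (cat.), CH2Cl2, −78 → −20 °C
Reagents that add atoms: 1,2-bis(trimethylsilyloxy)ethane, C[Si](C)(C)OCCO[Si](C)(C)C
Why: Noyori ketalisation of the only ketone under aprotic conditions, which leave the double bond in place (C4 has no hydrogen to allow migration) and spare the acetate and the silyl ether.

Step 7
Reactants: 9 ketal acetate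
Product: 10 1-[(8R)-6-methyl-8-(propan-2-yl)-8-(triethylsilyloxy)-1,4-dioxaspiro[4.4]non-6-en-7-yl]ethanol
Conditions: K2CO3 (cat.), MeOH, rt
Reagents that add atoms: none
Why: Base-catalysed transesterification removes the acetate; the ketal and the tertiary triethylsilyl ether are stable to methanolic carbonate.

Step 8
Reactants: 10 allylic alcohol
Product: 11 1-[(8R)-6-methyl-8-(propan-2-yl)-8-(triethylsilyloxy)-1,4-dioxaspiro[4.4]non-6-en-7-yl]ethanone
Conditions: Dess–Martin periodinane, CH2Cl2, 0 °C → rt
Reagents that add atoms: none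
Why: Dess–Martin oxidation of the secondary allylic alcohol gives the methyl ketone (C6) under nearly neutral conditions.

Step 9
Reactants: 11 methyl ketone
Product: 13 (8R)-7-[1-(tert-butyldimethylsilyloxy)ethenyl]-6-methyl-8-(propan-2-yl)-8-(triethylsilyloxy)-1,4-dioxaspiro[4.4]non-6-ene, via lithium enolate 12 (not isolated)
Conditions: LiN(iPr)2, THF, −78 °C; then t-BuMe2SiCl, DMPU, −78 → 0 °C
Reagents that add atoms: tert-butyldimethylsilyl chloride, CC(C)(C)[Si](C)(C)Cl
Why: Kinetic deprotonation of the acetyl methyl (C7) and O-silylation give the cross-conjugated 2-silyloxydiene; the C2 ketal removes every other acidic site and any β-elimination of the C4 oxygen.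

Step 10
Reactants: 14 methyl but-3-enoate
Product: 15 methyl 2-diazobut-3-enoate
Conditions: p-ABSA, DBU, MeCN, 0 °C; pentane extraction, used cold at once
Reagents that add atoms: 4-acetamidobenzenesulfonyl azide, CC(=O)Nc1ccc(cc1)S(=O)(=O)N=[N+]=[N-]
Why: Regitz diazo transfer to the α-carbon, which is activated by both the ester and the vinyl group; the vinyldiazoacetate closes to a pyrazole on standing, so it is made cold and used directly.

Step 11
Reactants: 13 2-silyloxydiene; 15 methyl 2-diazobut-3-enoate (3 equiv, slow addition)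
Product: 17 cycloheptadiene ester (C8 CO2Me; C8=C9; C5=C6 with C6-OTBS; C2 dioxolane; C4 β-OSiEt3 α-iPr; C1 β-Me), via cis-divinylcyclopropane 16 (not isolated)
Conditions: Rh2(S-DOSP)4 (dirhodium tetrakis[(S)-N-(p-dodecylbenzenesulfonyl)prolinate], 2 mol %), hexanes, −40 °C → rt; then toluene, 80 °C
Reagents that add atoms: none
Why: The donor/acceptor rhodium carbenoid from 15 adds its carbene carbon C8 to the terminal enol ether C6=C7 (forming C7–C8 and C6–C8) with the vinyl group cis to the cyclopentenyl group, and 16 then undergoes a Cope [3,3] shift through a boat transition state that breaks C6–C8 and joins C10 to C1; this is the known tandem cyclopropanation/Cope rearrangement (formal 4+3 cycloaddition) of vinyldiazoacetates with 2-silyloxydienes. Ring B (seven-membered) is closed by this pericyclic shift, driven by release of cyclopropane strain. The one new stereocentre, C1 (R, methyl β), follows stereospecifically from the cyclopropane configuration: the (S)-prolinate catalyst is expected to place C8 under the α face of the cyclopentene, so C10 bonds to C1 anti to the C4 silyloxy group, with C4 acting only as a matched or mismatched secondary influence. Chemoselectivity for the enol ether over the tetrasubstituted C1=C5 alkene and the ketal oxygens comes from the electrophilic carbenoid and slow addition, and the hydrocarbon solvent suppresses zwitterionic 3+2 closure. Heating is needed for the Cope step because the C1 methyl is the inward-pointing group of the boat.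

Step 12
Reactants: 17 cycloheptadiene ester
Product: 18 trans-fused hydroxy ketone (C6 ketone; C5 α-H; C4 β-OH; C2 dioxolane; C8 CO2Me with C8=C9)
Conditions: HF·pyridine, pyridine, THF, 0 °C → rt; used at once
Reagents that add atoms: none
Why: Fluoride-mediated cleavage of the silyl enol ether and of the tertiary silyl ether; the enol is protonated at C5 from the α face, opposite the C1 methyl and the C4 oxygen, which gives the trans fusion (also the more stable epimer, since C6 then avoids the α-isopropyl group), and the non-basic medium keeps C8=C9 from moving into conjugation with the ketone.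

Step 13
Reactants: 18 trans-fused hydroxy ketone
Product: 19 4β,6α-diol (C6 α-OH; otherwise as 18)
Conditions: Me4NBH(OAc)3, MeCN/AcOH, −30 → 0 °C
Reagents that add atoms: none
Why: Evans–Saksena reduction: the C4 hydroxyl exchanges onto boron and hydride is delivered internally to the β face of the C6 carbonyl, which sets the 6α (1,3-anti) alcohol; the enoate is inert to the reagent.

Step 14
Reactants: 19 4β,6α-diol
Product: 20 6α-silyl ether (C6 α-OTBS; C4 β-OH free)
Conditions: t-BuMe2SiOTf (1.2 equiv), 2,6-lutidine, CH2Cl2, −78 °C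
Reagents that add atoms: tert-butyldimethylsilyl triflate, CC(C)(C)[Si](C)(C)OS(=O)(=O)C(F)(F)F
Why: Silylation selects the secondary C6 hydroxyl over the tertiary C4 hydroxyl, which is flanked by the isopropyl group and the ring fusion.

Step 15
Reactants: 20 6α-silyl ether
Product: 21 γ-keto enoate (C10 ketone conjugated with C8=C9 and the C8 ester)
Conditions: Rh2(cap)4 (1 mol %), t-BuOOH, K2CO3 (0.5 equiv), 1,2-dichloroethane, 40 °C
Reagents that add atoms: tert-butyl hydroperoxide, CC(C)(C)OO
Why: Allylic oxidation of an α,β-unsaturated ester at its γ-methylene: hydrogen abstraction at C10 gives a radical delocalised onto the ester-bearing C8, which is why C10 is preferred over C7.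

Step 16
Reactants: 21 γ-keto enoate
Product: 22 triol (C10 β-OH; C8 CH2OH; C4 β-OH; C6 α-OTBS)
Conditions: iBu2AlH (excess), CH2Cl2, −78 °C
Reagents that add atoms: none
Why: 1,2-Reduction of the ketone and of the conjugated ester in one operation; hydride reaches C10 from the α face, anti to the axial C1 methyl on the neighbouring quaternary carbon (as 17-keto steroids give 17β-alcohols), which sets the 10β alcohol.

Step 17
Reactants: 22 triol
Product: 24 primary allylic chloride (C8 CH2Cl), via primary allylic mesylate 23 (not isolated)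
Conditions: MeSO2Cl (1.2 equiv), LiCl, 2,4,6-collidine, DMF, 0 °C
Reagents that add atoms: lithium chloride, [Li+].[Cl-]; methanesulfonyl chloride, CS(=O)(=O)Cl (its atoms stay only in 23)
Why: Collington–Meyers conversion of a primary allylic alcohol into the chloride; the neopentyl secondary C10 hydroxyl and the tertiary C4 hydroxyl react far more slowly.

Step 18
Reactants: 24 primary allylic chloride
Product: 25 8-methyl diol (C8 Me; C10 β-OH; C4 β-OH; C6 α-OTBS; C2 dioxolane)
Conditions: LiBHEt3 (excess), THF, 0 °C → rt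
Reagents that add atoms: none
Why: Direct SN2 hydride displacement of the primary allylic chloride gives the C8 methyl without moving the trisubstituted C8=C9 alkene.

Step 19
Reactants: 25 8-methyl diol
Product: 26 10β-benzoate
Conditions: PhCOCl, pyridine, DMAP (cat.), CH2Cl2, rt
Reagents that add atoms: benzoyl chloride, O=C(Cl)c1ccccc1
Why: Nucleophile-catalysed acylation of the only secondary hydroxyl; the tertiary C4 hydroxyl does not acylate under these conditions.

Step 20
Reactants: 26 10β-benzoate
Product: 27 C2 ketone (C4 β-OH; C6 α-OTBS; C10 β-OBz)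
Conditions: PPTS, acetone/H2O, 50 °C
Reagents that add atoms: water, O
Why: Mild acid hydrolysis of the dioxolane; the hindered secondary silyl ether, the benzoate and the tertiary alcohol tolerate pyridinium tosylate.

Step 21
Reactants: 27 C2 ketone
Product: 28 2α-alcohol
Conditions: Me4NBH(OAc)3, MeCN/AcOH, −20 °C → rt
Reagents that add atoms: none
Why: Second Evans–Saksena reduction: boron bound to the 4β hydroxyl delivers hydride across ring A to the β face of C2, giving the trans-1,3 (2α) alcohol that an external hydride, which would attack anti to the C1 methyl, would not give.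

Step 22
Reactants: 28 2α-alcohol
Product: 29 2α-acetate
Conditions: Ac2O, pyridine, DMAP (cat.), CH2Cl2, 0 °C → rt
Reagents that add atoms: acetic anhydride, CC(=O)OC(C)=O
Why: Acetylation of the only free secondary hydroxyl; the tertiary C4 hydroxyl reacts much more slowly and is left free.

Step 23
Reactants: 29 2α-acetate
Product: 30 6α-alcohol (C2 α-OAc; C10 β-OBz; C4 β-OH)
Conditions: HF·pyridine, pyridine, THF, rt
Reagents that add atoms: none
Why: Buffered fluoride cleaves the silyl ether without touching the acetate or the benzoate and without acyl migration.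

Step 24
Reactants: 30 6α-alcohol
Product: 31 CNP0248576.1 (target)
Conditions: angelic acid, 2,4,6-trichlorobenzoyl chloride, Et3N, toluene, rt; then 30, 80 °C
Reagents that add atoms: angelic acid, C/C=C(/C)C(=O)O
Why: Yamaguchi esterification through the preformed mixed anhydride, without a nucleophilic catalyst, acylates the C6 hydroxyl and keeps the (Z) geometry of the angelate; the tertiary C4 hydroxyl stays free.

**Compound list**

1 | (S)-terpinen-4-ol | CC1=CC[C@](O)(C(C)C)CC1 | starting material
2 | (S)-terpinen-4-ol triethylsilyl ether | CC1=CC[C@](O[Si](CC)(CC)CC)(C(C)C)CC1 | intermediate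
3 | secondary ozonide of 2 (1,2,4-trioxolane, diastereomer mixture at the trioxolane carbons) | CC12OOC(O1)C[C@](O[Si](CC)(CC)CC)(C(C)C)CC2 | intermediate (not isolated)
4 | (S)-6-oxo-3-(propan-2-yl)-3-(triethylsilyloxy)heptanal | CC(=O)CC[C@@](O[Si](CC)(CC)CC)(C(C)C)CC=O | intermediate
5 | (R)-2-methyl-5-(propan-2-yl)-5-(triethylsilyloxy)cyclopent-1-ene-1-carbaldehyde | O=CC1=C(C)CC[C@@]1(O[Si](CC)(CC)CC)C(C)C | intermediate
6 | bromomagnesium alkoxide of 1-[(R)-2-methyl-5-(propan-2-yl)-5-(triethylsilyloxy)cyclopent-1-en-1-yl]ethanol (both carbinol epimers) | CC(O[Mg]Br)C1=C(C)CC[C@@]1(O[Si](CC)(CC)CC)C(C)C | intermediate (not isolated)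
7 | 1-[(R)-2-methyl-5-(propan-2-yl)-5-(triethylsilyloxy)cyclopent-1-en-1-yl]ethyl acetate (both carbinol epimers) | CC(OC(C)=O)C1=C(C)CC[C@@]1(O[Si](CC)(CC)CC)C(C)C | intermediate
8 | 1-[(R)-2-methyl-3-oxo-5-(propan-2-yl)-5-(triethylsilyloxy)cyclopent-1-en-1-yl]ethyl acetate | CC(OC(C)=O)C1=C(C)C(=O)C[C@@]1(O[Si](CC)(CC)CC)C(C)C | intermediate
9 | 1-[(8R)-6-methyl-8-(propan-2-yl)-8-(triethylsilyloxy)-1,4-dioxaspiro[4.4]non-6-en-7-yl]ethyl acetate | CC(OC(C)=O)C1=C(C)C2(OCCO2)C[C@@]1(O[Si](CC)(CC)CC)C(C)C | intermediate
10 | 1-[(8R)-6-methyl-8-(propan-2-yl)-8-(triethylsilyloxy)-1,4-dioxaspiro[4.4]non-6-en-7-yl]ethanol | CC(O)C1=C(C)C2(OCCO2)C[C@@]1(O[Si](CC)(CC)CC)C(C)C | intermediate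
11 | 1-[(8R)-6-methyl-8-(propan-2-yl)-8-(triethylsilyloxy)-1,4-dioxaspiro[4.4]non-6-en-7-yl]ethanone | CC(=O)C1=C(C)C2(OCCO2)C[C@@]1(O[Si](CC)(CC)CC)C(C)C | intermediate
12 | lithium enolate of 11 | [Li]OC(=C)C1=C(C)C2(OCCO2)C[C@@]1(O[Si](CC)(CC)CC)C(C)C | intermediate (not isolated)
13 | (8R)-7-[1-(tert-butyldimethylsilyloxy)ethenyl]-6-methyl-8-(propan-2-yl)-8-(triethylsilyloxy)-1,4-dioxaspiro[4.4]non-6-ene | C=C(O[Si](C)(C)C(C)(C)C)C1=C(C)C2(OCCO2)C[C@@]1(O[Si](CC)(CC)CC)C(C)C | intermediate
14 | methyl but-3-enoate | C=CCC(=O)OC | starting material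
15 | methyl 2-diazobut-3-enoate | COC(=O)C(=[N+]=[N-])C=C | intermediate
16 | methyl (1S,2R)-2-(tert-butyldimethylsilyloxy)-1-ethenyl-2-[(8R)-6-methyl-8-(propan-2-yl)-8-(triethylsilyloxy)-1,4-dioxaspiro[4.4]non-6-en-7-yl]cyclopropane-1-carboxylate (vinyl cis to the cyclopentenyl group) | COC(=O)[C@]1(C=C)C[C@@]1(O[Si](C)(C)C(C)(C)C)C2=C(C)C3(OCCO3)C[C@@]2(O[Si](CC)(CC)CC)C(C)C | intermediate (not isolated)
17 | cycloheptadiene ester (C8 CO2Me; C8=C9; C5=C6 with C6-OTBS; C2 dioxolane; C4 β-OSiEt3 α-iPr; C1 β-Me) | COC(=O)C1=CC[C@@]2(C)C3(OCCO3)C[C@@](O[Si](CC)(CC)CC)(C(C)C)C2=C(O[Si](C)(C)C(C)(C)C)C1 | intermediate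
18 | trans-fused hydroxy ketone (C6 ketone; C5 α-H; C4 β-OH; C2 dioxolane; C8 CO2Me) | O=C1CC(C(=O)OC)=CC[C@@]2(C)C3(OCCO3)C[C@@](O)(C(C)C)[C@H]12 | intermediate
19 | 4β,6α-diol | O[C@H]1CC(C(=O)OC)=CC[C@@]2(C)C3(OCCO3)C[C@@](O)(C(C)C)[C@H]12 | intermediate
20 | 6α-silyl ether (C6 α-OTBS; C4 β-OH) | CC(C)(C)[Si](C)(C)O[C@H]1CC(C(=O)OC)=CC[C@@]2(C)C3(OCCO3)C[C@@](O)(C(C)C)[C@H]12 | intermediate
21 | γ-keto enoate (C10 ketone) | CC(C)(C)[Si](C)(C)O[C@H]1CC(C(=O)OC)=CC(=O)[C@@]2(C)C3(OCCO3)C[C@@](O)(C(C)C)[C@H]12 | intermediate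
22 | triol (C10 β-OH; C8 CH2OH; C4 β-OH; C6 α-OTBS) | CC(C)(C)[Si](C)(C)O[C@H]1CC(CO)=C[C@H](O)[C@@]2(C)C3(OCCO3)C[C@@](O)(C(C)C)[C@H]12 | intermediate
23 | primary allylic mesylate of 22 | CC(C)(C)[Si](C)(C)O[C@H]1CC(COS(C)(=O)=O)=C[C@H](O)[C@@]2(C)C3(OCCO3)C[C@@](O)(C(C)C)[C@H]12 | intermediate (not isolated)
24 | primary allylic chloride (C8 CH2Cl) | CC(C)(C)[Si](C)(C)O[C@H]1CC(CCl)=C[C@H](O)[C@@]2(C)C3(OCCO3)C[C@@](O)(C(C)C)[C@H]12 | intermediate
25 | 8-methyl diol (C10 β-OH; C4 β-OH; C6 α-OTBS; C2 dioxolane) | CC(C)(C)[Si](C)(C)O[C@H]1CC(C)=C[C@H](O)[C@@]2(C)C3(OCCO3)C[C@@](O)(C(C)C)[C@H]12 | intermediate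
26 | 10β-benzoate | CC(C)(C)[Si](C)(C)O[C@H]1CC(C)=C[C@H](OC(=O)c3ccccc3)[C@@]2(C)C4(OCCO4)C[C@@](O)(C(C)C)[C@H]12 | intermediate
27 | C2 ketone (C4 β-OH; C6 α-OTBS; C10 β-OBz) | CC(C)(C)[Si](C)(C)O[C@H]1CC(C)=C[C@H](OC(=O)c3ccccc3)[C@@]2(C)C(=O)C[C@@](O)(C(C)C)[C@H]12 | intermediate
28 | 2α-alcohol | CC(C)(C)[Si](C)(C)O[C@H]1CC(C)=C[C@H](OC(=O)c3ccccc3)[C@@]2(C)[C@@H](O)C[C@@](O)(C(C)C)[C@H]12 | intermediate
29 | 2α-acetate | CC(C)(C)[Si](C)(C)O[C@H]1CC(C)=C[C@H](OC(=O)c3ccccc3)[C@@]2(C)[C@@H](OC(C)=O)C[C@@](O)(C(C)C)[C@H]12 | intermediate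
30 | 6α-alcohol (C2 α-OAc; C10 β-OBz; C4 β-OH) | O[C@H]1CC(C)=C[C@H](OC(=O)c3ccccc3)[C@@]2(C)[C@@H](OC(C)=O)C[C@@](O)(C(C)C)[C@H]12 | intermediate
31 | CNP0248576.1 | C/C=C(/C)C(=O)O[C@H]1CC(C)=C[C@H](OC(=O)c2ccccc2)[C@@]2(C)[C@@H](OC(C)=O)C[C@@](O)(C(C)C)[C@H]12 | target

**Step count**

Total: 24 steps. Longest linear sequence: 23 steps (steps 1–9 and 11–24); step 10 is a one-step branch.

**Steps most likely to fail**

Step 11. Three things may go wrong:
- Facial control may be lost in the cyclopropanation if the C4 centre and the catalyst oppose each other.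
- The vinyl group may be delivered trans to the cyclopentenyl group, or the donor–acceptor cyclopropane may open to a zwitterion and close as a five-membered ring.
- The Cope step may be slow (inward C1 methyl; strain between the C6 silyloxy group and C4), so the cyclopropane decomposes on heating.

The fallback replaces catalyst control by a tether between O4 and O6. It sets out from 11: HF·pyridine removes the silyl ether to give 1-[(8R)-8-hydroxy-6-methyl-8-(propan-2-yl)-1,4-dioxaspiro[4.4]non-6-en-7-yl]ethanone F1. iPr2Si(OTf)2 and Et3N in CH2Cl2 silylate the hydroxyl and enolise the methyl ketone onto the same silicon, giving the cyclic diisopropylsilylene dienol ether F2. In F2 the six-membered siladioxane ring holds O6 on the β face beside O4, so only the cyclopropane with C8 under the α face can reach the boat. Addition of 15 with the achiral Rh2(OPiv)4 (dirhodium tetrapivalate) in hexanes should give the spiro cis-divinylcyclopropane F3, which on warming should rearrange to the silylene-bridged cycloadduct F4. HF·pyridine then cleaves the silylene and the enol ether and the route is rejoined at 18.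

Step 15. Hydrogen abstraction may occur at C7 (the other allylic methylene) or next to the C6 silyl ether, or over-oxidation may set in, because both allylic positions are hindered to a similar degree. The fallback places the oxygen through the ester dienolate instead of a radical. It sets out from 20: LiN(iPr)2 (excess, THF/DMPU, −78 °C) removes the γ-hydrogen at C10, and 2-(phenylsulfonyl)-3-phenyloxaziridine hydroxylates the dienolate at its α-carbon C8 to give the α-hydroxy-β,γ-unsaturated ester F5 (C9=C10, either C8 epimer). Pyridinium chlorochromate, (C5H5NH)[CrO3Cl], in CH2Cl2 then effects the Babler–Dauben oxidative 1,3-transposition of this tertiary allylic alcohol, and the route is rejoined at 21.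

Step 21. The hindered tertiary C4 hydroxyl may fail to exchange onto boron, so the ketone either does not react or is reduced externally from the α face, giving the wrong C2 epimer. The fallback accepts the external reduction and inverts. It sets out from 27: NaBH4 in MeOH at 0 °C should attack anti to the C1 methyl and give the 2β-alcohol F6. Mitsunobu reaction with acetic acid (PPh3, diisopropyl azodicarboxylate, toluene) inverts C2 and installs the acetate in the same operation, and the route is rejoined at 29.

**Further compounds**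

F1 | step 11 | 1-[(8R)-8-hydroxy-6-methyl-8-(propan-2-yl)-1,4-dioxaspiro[4.4]non-6-en-7-yl]ethanone | CC(=O)C1=C(C)C2(OCCO2)C[C@@]1(O)C(C)C
F2 | step 11 | cyclic diisopropylsilylene dienol ether (Si bridges O4 and O6; C6=C7 and C1=C5 exocyclic to the siladioxane ring) | C=C1O[Si](C(C)C)(C(C)C)O[C@@]2(C(C)C)CC3(OCCO3)C(C)=C12
F3 | step 11 | spiro cis-divinylcyclopropane (C6 spiro; not isolated) | COC(=O)[C@]1(C=C)C[C@]12O[Si](C(C)C)(C(C)C)O[C@@]3(C(C)C)CC4(OCCO4)C(C)=C23
F4 | step 11 | silylene-bridged cycloadduct (C8 CO2Me; C8=C9; C5=C6; O4–Si–O6) | COC(=O)C1=CC[C@@]2(C)C3(OCCO3)C[C@]4(C(C)C)O[Si](C(C)C)(C(C)C)OC(C1)=C24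
F5 | step 15 | α-hydroxy-β,γ-unsaturated ester (C8 OH and CO2Me; C9=C10; either C8 epimer) | CC(C)(C)[Si](C)(C)O[C@H]1CC(O)(C(=O)OC)C=C[C@@]2(C)C3(OCCO3)C[C@@](O)(C(C)C)[C@H]12
F6 | step 21 | 2β-alcohol (C2 epimer of 28) | CC(C)(C)[Si](C)(C)O[C@H]1CC(C)=C[C@H](OC(=O)c3ccccc3)[C@@]2(C)[C@H](O)C[C@@](O)(C(C)C)[C@H]12
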